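## Retrosynthetic overview

1. Target 18 comes from the bicyclic 13-formate 17. Compound 17 is made in one cascade from the open-chain tetraene 16, which already carries the C2 senecioate and both stereocentres (C2, C13). The cascade forms ring A first (C4–C5 bond) and ring B second (C9–C10 bond), then loses H-7.
2. The chain end is drawn as an isopropenyl group (C4=CH2) so that the C2 ester is homoallylic, not allylic. The (2R) ester carbon is the only element that steers the fold and so fixes C5, C9 and C10.
3. Tetraene diol 14 comes from a C6–C7 allyl–allyl union (sulfone alkylation, then reductive desulfonylation) of head fragment 8 and tail fragment 11.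
4. Head fragment 8 (C1–C6, C18–C20) comes from (R)-epichlorohydrin, an isopropenyl Grignard reagent, acetylide and a Negishi carboalumination.
5. Tail fragment 11 (C7–C9, C11–C17) comes from (S)-linalool by E-selective allylic oxidation and chlorination.

Assumption: labdane numbering is used for positions; (R)-epichlorohydrin and (S)-(+)-linalool are bought in high ee (the latter upgraded if needed), and all unnumbered reagents are commercial.

## Route

Step 1
Reactants: 1 (R)-epichlorohydrin
Product: 2 (R)-1-chloro-4-methylpent-4-en-2-ol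
Conditions: isopropenylmagnesium bromide (1.2 equiv), copper monoiodide CuI (10 mol%), THF, −40 to −20 °C; aqueous work-up
Reagents that add atoms: isopropenylmagnesium bromide, CC(=C)[Mg]Br
Why: Copper-catalysed Grignard opening of the terminal epoxide at its CH2 carbon (SN2) leaves the stereocentre (future C2) untouched, and the chloride survives at low temperature.

Step 2
Reactants: 2 (R)-1-chloro-4-methylpent-4-en-2-ol
Product: 4 (R)-2-methylhept-1-en-6-yn-4-ol, via (R)-2-(2-methylallyl)oxirane 3 (not isolated)
Conditions: lithium acetylide–ethylenediamine complex (3 equiv), DMSO, 0 °C to rt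
Reagents that add atoms: lithium acetylide ethylenediamine complex, [Li]C#C.NCCN
Why: Intramolecular Williamson closure of the chlorohydrin gives the epoxide, which the acetylide opens at CH2 (SN2), so no bond to the stereocentre is broken.

Step 3
Reactants: 4 (R)-2-methylhept-1-en-6-yn-4-ol
Product: 6 (2E,5R)-3,7-dimethylocta-2,7-diene-1,5-diol, via alkenyldimethylalane 5 (not isolated)
Conditions: Me3Al (3.5 equiv), Cp2ZrCl2 (0.25 equiv), CH2Cl2, 0 °C to rt; solvent change to THF, n-BuLi (1.1 equiv), −78 °C; paraformaldehyde (5 equiv), −78 °C to rt; aqueous Rochelle-salt work-up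
Reagents that add atoms: trimethylaluminium, C[Al](C)C; paraformaldehyde (as formaldehyde), C=O
Why: Negishi zirconium-catalysed syn-carboalumination places CH3 on the internal and Al on the terminal alkyne carbon (E-alkene, C20 cis to C6), and the alanate is hydroxymethylated with retention while the 1,1-disubstituted alkene does not react.

Step 4
Reactants: 6 (2E,5R)-3,7-dimethylocta-2,7-diene-1,5-diol
Product: 8 (4R,6E)-2,6-dimethyl-8-(phenylsulfonyl)octa-1,6-dien-4-ol, via allylic chloride 7 (not isolated)
Conditions: N-chlorosuccinimide (1.15 equiv), Me2S (1.3 equiv), CH2Cl2, −20 to 0 °C; then PhSO2Na (1.5 equiv), n-Bu4NI (5 mol%), DMF, rt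
Reagents that add atoms: N-chlorosuccinimide, O=C1CCC(=O)N1Cl (chlorine of 7 only); sodium benzenesulfinate, [Na+].[O-]S(=O)c1ccccc1
Why: Corey–Kim chlorination converts only the primary allylic alcohol (the secondary carbinol is returned on work-up), and SN2 S-alkylation of the sulfinate gives the E-allylic sulfone without touching the stereocentre.

Step 5
Reactants: 9 (S)-linalool
Product: 10 (2E,6S)-2,6-dimethylocta-2,7-diene-1,6-diol
Conditions: SeO2 (0.3 equiv), t-BuOOH (3 equiv), salicylic acid (0.1 equiv), CH2Cl2, rt
Reagents that add atoms: tert-butyl hydroperoxide, CC(C)(C)OO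
Why: Riley–Sharpless allylic oxidation (ene reaction, then 2,3-shift) oxidises only the E-methyl of the trisubstituted alkene, leaving the C13 stereocentre and the vinyl group untouched.

Step 6
Reactants: 10 (2E,6S)-2,6-dimethylocta-2,7-diene-1,6-diol
Product: 11 (3S,6E)-8-chloro-3,7-dimethylocta-1,6-dien-3-ol
Conditions: N-chlorosuccinimide (1.2 equiv), Me2S (1.4 equiv), CH2Cl2, −20 to 0 °C
Reagents that add atoms: N-chlorosuccinimide, O=C1CCC(=O)N1Cl
Why: Corey–Kim chlorination replaces the primary allylic hydroxyl by SN2 on its alkoxysulfonium salt with E geometry kept, while the hindered tertiary alcohol does not react.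

Step 7
Reactants: 8 (4R,6E)-2,6-dimethyl-8-(phenylsulfonyl)octa-1,6-dien-4-ol and 11 (3S,6E)-8-chloro-3,7-dimethylocta-1,6-dien-3-ol
Product: 13 (3S,6E,10E,13R)-3,7,11,15-tetramethyl-9-(phenylsulfonyl)hexadeca-1,6,10,15-tetraene-3,13-diol (both C9 epimers), via dilithiated sulfone 12 (not isolated)
Conditions: 8 (1.2 equiv), n-BuLi (2.4 equiv), THF–DMPU 5:1, −78 °C; then 11 (1.0 equiv), −78 to −30 °C; aqueous work-up
Reagents that add atoms: none
Why: Biellmann-type alkylation, in which the α-sulfonyl allyl carbanion attacks the primary allylic chloride at its α-carbon (SN2), joins C6 to C7 with both E-alkenes kept, and the new sulfone-bearing centre is removed in the next step.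

Step 8
Reactants: 13 (3S,6E,10E,13R)-3,7,11,15-tetramethyl-9-(phenylsulfonyl)hexadeca-1,6,10,15-tetraene-3,13-diol
Product: 14 (3S,6E,10E,13R)-3,7,11,15-tetramethylhexadeca-1,6,10,15-tetraene-3,13-diol
Conditions: PdCl2(dppp) (5 mol%), LiBHEt3 (4.5 equiv), THF, 0 °C to rt
Reagents that add atoms: none
Why: In this palladium-catalysed reductive desulfonylation, zerovalent palladium ionises the allylic sulfone to a π-allyl complex and hydride is delivered to the less substituted terminus (C6), so the C5=C10 alkene keeps its position and E geometry.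

Step 9
Reactants: 14 (3S,6E,10E,13R)-3,7,11,15-tetramethylhexadeca-1,6,10,15-tetraene-3,13-diol
Product: 15 (4R,6E,10E,14S)-14-hydroxy-2,6,10,14-tetramethylhexadeca-1,6,10,15-tetraen-4-yl 3-methylbut-2-enoate
Conditions: 3-methylbut-2-enoic acid (1.5 equiv), DCC (1.5 equiv), DMAP (0.2 equiv), CH2Cl2, 0 °C to rt
Reagents that add atoms: 3-methylbut-2-enoic acid, CC(C)=CC(=O)O
Why: Steglich esterification acylates only the secondary alcohol (the tertiary allylic alcohol is too hindered), and carbodiimide activation avoids the ketene pathway that deconjugates the acid chloride.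

Step 10
Reactants: 15 (4R,6E,10E,14S)-14-hydroxy-2,6,10,14-tetramethylhexadeca-1,6,10,15-tetraen-4-yl 3-methylbut-2-enoate
Product: 16 (4R,6E,10E,14S)-14-(formyloxy)-2,6,10,14-tetramethylhexadeca-1,6,10,15-tetraen-4-yl 3-methylbut-2-enoate
Conditions: acetic formic anhydride (5 equiv), pyridine, CH2Cl2, −20 to 0 °C
Reagents that add atoms: acetic formic anhydride, CC(=O)OC=O
Why: Mixed-anhydride formylation transfers the small formyl group to the tertiary alcohol under buffered conditions that do not ionise the allylic C–O bond, and the formate makes the C13 oxygen non-nucleophilic for the cascade.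

Step 11
Reactants: 16 (4R,6E,10E,14S)-14-(formyloxy)-2,6,10,14-tetramethylhexadeca-1,6,10,15-tetraen-4-yl 3-methylbut-2-enoate
Product: 18 target: 13-hydroxy-ent-labda-7,14-dien-2-yl 3-methylbut-2-enoate with 2R,5R,9R,10R,13S configuration (ester equatorial and cis to H-5), via bicyclic 13-formate 17 (not isolated)
Conditions: [N,N′-bis(3,5-di-tert-butylsalicylidene)-1,2-cyclohexanediaminato]cobalt (C36H52CoN2O2, 5 mol%), N-fluoro-2,4,6-trimethylpyridinium triflate (1.3 equiv), PhSiH3 (1.3 equiv), (CF3)2CHOH, 0.02 M, 0 °C; concentrate; then K2CO3 (0.3 equiv), MeOH, 0 °C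
Reagents that add atoms: none
Why: Proposed new method: a cobalt hydride formed from the salen complex, the N-fluoropyridinium oxidant and the silane transfers a hydrogen atom selectively to the 1,1-disubstituted C4=CH2 alkene (the trisubstituted, conjugated and ester-deactivated vinyl alkenes react far more slowly), the tertiary C4 radical is oxidised to the same C4 cation that the cyclase makes by protonation, and this cation is captured through a chair–chair fold with the C2 ester equatorial (an axial ester would clash with the C4 and C10 methyl groups), so the (2R) centre sets 5R, 10R and 9R by anti addition across the two E-alkenes before the liberated collidine removes H-7 (any exocyclic isomer is re-engaged by the catalyst and funnelled to the 7-ene) and buffered methanolysis then cleaves only the formate; the closest known reaction type is the cobalt-catalysed hydrogen-atom-transfer radical–polar crossover bicyclisation of methallyl-terminated polyenes that ends on an arene.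

## Compound list

1 | (R)-epichlorohydrin | ClC[C@H]1CO1 | starting material
2 | (R)-1-chloro-4-methylpent-4-en-2-ol | C=C(C)C[C@@H](O)CCl | intermediate
3 | (R)-2-(2-methylallyl)oxirane | C=C(C)C[C@@H]1CO1 | intermediate
4 | (R)-2-methylhept-1-en-6-yn-4-ol | C=C(C)C[C@@H](O)CC#C | intermediate
5 | E-alkenyldimethylalane from 4 (Al on C5 cis to the new C20 methyl; oxygen as dimethylaluminium alkoxide) | C=C(C)C[C@@H](O[Al](C)C)C/C(C)=C/[Al](C)C | intermediate
6 | (2E,5R)-3,7-dimethylocta-2,7-diene-1,5-diol | C=C(C)C[C@@H](O)C/C(C)=C/CO | intermediate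
7 | (4R,6E)-8-chloro-2,6-dimethylocta-1,6-dien-4-ol | C=C(C)C[C@@H](O)C/C(C)=C/CCl | intermediate
8 | (4R,6E)-2,6-dimethyl-8-(phenylsulfonyl)octa-1,6-dien-4-ol | C=C(C)C[C@@H](O)C/C(C)=C/CS(=O)(=O)c1ccccc1 | intermediate
9 | (S)-linalool | C=C[C@@](C)(O)CCC=C(C)C | starting material
10 | (2E,6S)-2,6-dimethylocta-2,7-diene-1,6-diol | C=C[C@@](C)(O)CC/C=C(\C)CO | intermediate
11 | (3S,6E)-8-chloro-3,7-dimethylocta-1,6-dien-3-ol | C=C[C@@](C)(O)CC/C=C(\C)CCl | intermediate
12 | dilithio derivative of 8 (lithium alkoxide, α-sulfonyl allyl carbanion) | C=C(C)C[C@@H](O[Li])C/C(C)=C/C([Li])S(=O)(=O)c1ccccc1 | intermediate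
13 | (3S,6E,10E,13R)-3,7,11,15-tetramethyl-9-(phenylsulfonyl)hexadeca-1,6,10,15-tetraene-3,13-diol, C9 epimers | C=C[C@@](C)(O)CC/C=C(\C)CC(S(=O)(=O)c1ccccc1)/C=C(\C)C[C@H](O)CC(C)=C | intermediate
14 | (3S,6E,10E,13R)-3,7,11,15-tetramethylhexadeca-1,6,10,15-tetraene-3,13-diol | C=C[C@@](C)(O)CC/C=C(\C)CC/C=C(\C)C[C@H](O)CC(C)=C | intermediate
15 | (4R,6E,10E,14S)-14-hydroxy-2,6,10,14-tetramethylhexadeca-1,6,10,15-tetraen-4-yl 3-methylbut-2-enoate | C=C[C@@](C)(O)CC/C=C(\C)CC/C=C(\C)C[C@H](OC(=O)C=C(C)C)CC(C)=C | intermediate
16 | (4R,6E,10E,14S)-14-(formyloxy)-2,6,10,14-tetramethylhexadeca-1,6,10,15-tetraen-4-yl 3-methylbut-2-enoate | C=C[C@@](C)(OC=O)CC/C=C(\C)CC/C=C(\C)C[C@H](OC(=O)C=C(C)C)CC(C)=C | intermediate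
17 | 13-O-formyl derivative of the target (2R,5R,9R,10R,13S) | C=C[C@@](C)(OC=O)CC[C@@H]1C(C)=CC[C@@H]2C(C)(C)C[C@@H](OC(=O)C=C(C)C)C[C@@]12C | intermediate
18 | 13-hydroxy-ent-labda-7,14-dien-2-yl 3-methylbut-2-enoate (2R,5R,9R,10R,13S), CNP0252389.1 | C=C[C@@](C)(O)CC[C@@H]1C(C)=CC[C@@H]2C(C)(C)C[C@@H](OC(=O)C=C(C)C)C[C@@]12C | target

## Step count and risks

Total steps: 11. Longest linear sequence: 9 steps (1, 2, 3, 4, 7, 8, 9, 10, 11 from (R)-epichlorohydrin); the linalool branch adds steps 5 and 6.

The three steps most likely to fail: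

**Step 11 (bicyclisation).** The risks are capture of the C4 cation by the C2 ester carbonyl (a six-membered dioxanylium ion), hydrogen-atom transfer to the vinyl group, solvolysis of the tertiary allylic formate, and alkene-isomer mixtures at C8. The fallback sets out from 14 and moves the acylation behind the ring formation. Both hydroxyls are silylated (triethylsilyl triflate, 2,6-lutidine, CH2Cl2, −78 °C) to give the bis(triethylsilyl) ether of 14 F1. The same cobalt hydrogen-atom-transfer cascade on F1 gives the bicyclic bis(triethylsilyl) ether F2; here a bulky equatorial silyloxy group steers the fold and no ester is present. TBAF in THF at 40 °C gives the bicyclic 2,13-diol F3. Steglich acylation of its secondary equatorial C2 hydroxyl (3-methylbut-2-enoic acid, DCC, DMAP) comes back to the route at 18.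

**Step 10 (tertiary allylic formate).** The risks are incomplete formylation, allylic rearrangement, and loss of the formate on silica. The fallback sets out from 15 and replaces the ester by a silyl ether. Triethylsilyl triflate and 2,6-lutidine at −78 °C give the 14-O-triethylsilyl ether of 15 F4. The conditions of step 11 (without the methanolysis) give the bicyclic 13-O-triethylsilyl ether F5. HF·pyridine in THF–pyridine at 0 °C comes back to the route at 18.

**Step 7 (alkylation of a dianion with an unprotected chloro alcohol).** The risks are proton transfer, O-alkylation and γ-alkylation. The fallback sets out from 7 (isolated after the chlorination half of step 4) and 11, and uses a direct allyl–allyl coupling without sulfone. Both are protected (tert-butyldimethylsilyl triflate, 2,6-lutidine) as the silyl ether of 7 F6 and the silyl ether of 11 F7. F6 is converted to its allylbarium reagent with activated barium metal (BaI2 and 2 equiv lithium biphenylide, THF, −78 °C) and coupled with F7; this coupling is α,α′-selective and keeps E geometry. The product is the bis(tert-butyldimethylsilyl) ether of 14 F8. TBAF in THF at 50 °C comes back to the route at 14, so steps 7 and 8 are both bypassed.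

Further compounds
F1 | step 11 | bis(triethylsilyl) ether of 14 | C=C[C@@](C)(O[Si](CC)(CC)CC)CC/C=C(\C)CC/C=C(\C)C[C@H](O[Si](CC)(CC)CC)CC(C)=C
F2 | step 11 | bicyclic bis(triethylsilyl) ether (2,13-bis-O-triethylsilyl-ent-labda-7,14-diene-2,13-diol, 2R,5R,9R,10R,13S) | C=C[C@@](C)(O[Si](CC)(CC)CC)CC[C@@H]1C(C)=CC[C@@H]2C(C)(C)C[C@@H](O[Si](CC)(CC)CC)C[C@@]12C
F3 | step 11 | bicyclic 2,13-diol (ent-labda-7,14-diene-2,13-diol, 2R,5R,9R,10R,13S) | C=C[C@@](C)(O)CC[C@@H]1C(C)=CC[C@@H]2C(C)(C)C[C@@H](O)C[C@@]12C
F4 | step 10 | 14-O-triethylsilyl ether of 15 | C=C[C@@](C)(O[Si](CC)(CC)CC)CC/C=C(\C)CC/C=C(\C)C[C@H](OC(=O)C=C(C)C)CC(C)=C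
F5 | step 10 | bicyclic 13-O-triethylsilyl ether of 18 | C=C[C@@](C)(O[Si](CC)(CC)CC)CC[C@@H]1C(C)=CC[C@@H]2C(C)(C)C[C@@H](OC(=O)C=C(C)C)C[C@@]12C
F6 | step 7 | tert-butyldimethylsilyl ether of 7 | C=C(C)C[C@@H](O[Si](C)(C)C(C)(C)C)C/C(C)=C/CCl
F7 | step 7 | tert-butyldimethylsilyl ether of 11 | C=C[C@@](C)(O[Si](C)(C)C(C)(C)C)CC/C=C(\C)CCl
F8 | step 7 | bis(tert-butyldimethylsilyl) ether of 14 | C=C[C@@](C)(O[Si](C)(C)C(C)(C)C)CC/C=C(\C)CC/C=C(\C)C[C@H](O[Si](C)(C)C(C)(C)C)CC(C)=C
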